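## The problem

Compound 31 is a halimane-type diterpenoid ester. It is a Δ1(10)-octalin whose rings A and B share the C5–C10 bond, whose only ring alkene runs from the fusion carbon C10 to C1 inside ring A, and whose quaternary C9 carries the oxygenated C11–C15 chain. Six stereocentres have to be set: the quaternary C4 (methyl and methoxycarbonyl), the fusion hydrogen at C5, C8, the quaternary C9 and, two methylene groups away from the rings, the tertiary carbinol C13 and the acetoxy carbon C14. C8 can control C9, because a nucleophile enters a 3,4-dimethylcyclohexenone anti to the C8 methyl. C9 itself bears a methyl group and a two-carbon arm of similar size and is a poor director for ring A, so C4 and C5, which are neighbours but remote from C8 and C9, need external control, while C13 and C14 must be bought or set locally. The C1=C10 alkene is trisubstituted and would slide to the tetrasubstituted C5=C10 position under acid, the C13 alcohol is tertiary and dehydrates readily, and the two acetates tolerate neither base nor nucleophiles, so acetylation comes last and the late steps stay near neutral. The enabling feature is that C1 and C10 are adjacent in ring A and that C10 can be the hydrogen-bearing end of a ring B C5=C10 alkene. An acyl cation at C1, tied through C2–C4 to C5, can reach only C10, leaves its charge on the tertiary C5 and, after proton loss, closes ring A as a C1 ketone conjugated to C5=C10. That enone holds every handle ring A still needs: C4 becomes the γ-carbon of a vinylogous β-keto ester, and the C1 oxygen can be traded for H5 with a shift of the alkene to C1=C10.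

## Retrosynthesis

**Acetates and diol.** The two acetyl C–O bonds of 31 are cut first, giving triol 30. The tertiary C13 hydroxyl needs no protection because it does not acylate under Ac2O/pyridine. The 14,15-diol is carried as the acetonide 29, which arrives with the chiral-pool fragment.

**C13.** In 29 the C13–methyl bond is cut to give ketone 28, and then C12–C13 is cut to give iodide 24 and thioester 26. This order lets C14 be bought and C13 be set by a chelate between the ketone and the C14 oxygen. The reverse order (chain nucleophile onto a methyl ketone) would give the C13 epimer under the same chelate. Cuts at C11–C12 or C13–C14 would need chiral fragments that are not on the shelf. The forward ketone synthesis must spare the C4 ester, which calls for an organozinc and a thioester.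

**The C11–C12 handle.** Iodide 24 comes from alcohol 23 and this from the vinyl compound 21. A vinyl group on C9 is the smallest latent form of C11–C12 and survives acid anhydride, base and hydride. 21 holds all four ring stereocentres and nothing else.

**H5 and the C1=C10 alkene.** The C5–H bond of 21 is cut together with a 1,3-shift of the alkene. The retron is an allylic diazene on C1, made from the allylic alcohol 17 with inversion, and 17 comes from enone 16. Reducing the tosylhydrazone of 16 with a borane would reach the same diazene more directly, but the face chosen at C1 would then depend on telling the C9 methyl from the C9 vinyl group. A catalyst-controlled ketone reduction fixes C1, and a stereospecific displacement and retro-ene step then relay it to C5.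

**C4–methyl.** The methyl group of 16 is cut to give the C4–H ester 14. Methylation must come before C5 exists: with a stereogenic C5 next door, the ester enolate would be alkylated under the influence of the C5–C6 bond, with no reliable bias toward the required methyl face. In 14 the two faces of C4 are nearly equivalent and a chiral counter-ion can choose between them.

**C1–C10 (ring A).** Cutting C1–C10 of 14 gives the monocyclic acid 12. The alternatives are less attractive: an aldol or Claisen closure at C1–C2 or C4–C5 would need a C10 or C5 carbonyl flanked by the quaternary C9. The acylium closure uses the alkene that the ring B synthesis delivers anyway. The forward step needs only regiochemistry.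

**C4–C5.** Acid 12 comes from the mixed diester 10 by selective loss of a tert-butyl group. 10 is cut between C4 and C5 into enol triflate 6 and the 2-bromoglutarate 8. A dimethyl glutarate would require a hydrolysis that tells two methyl esters apart. The tert-butyl/methyl pair removes that question.

**Ring B.** Triflate 6 is the trapped enolate of a vinyl conjugate addition (4) to enone 3, which forms C9–C11 anti to the C8 methyl. 3 comes from 1 by methyl conjugate addition to the silyl enol ether 2 and re-oxidation. The C8 centre of 1 thus sets C9.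

**Side fragments.** Bromide 8 is made from the glutamate diester salt 7, and thioester 26 from the glycerate acetonide 25.

## Roads not taken

**Alternative 1:** Ring A is cut at C2–C3 and C4–C5 (a Diels–Alder retron), and ring B at C5–C10 with C1–C2 (enyne metathesis). Forward, the open-chain 1,7-enyne A1 would be closed by a second-generation Grubbs catalyst to the ring B vinylcyclohexene A2. A2 would then add methacrolein A3 to give the bicyclic aldehyde A4 with the alkene already at C1=C10.
- Merits: two rings and four C–C bonds form in one operation, and C4 and C5 arise together in a concerted step. This is shorter to the core than the chosen plan.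
- Weak points: the face of the diene is chosen by C9, whose methyl and silyloxymethyl groups differ little. An α-methyl dienophile gives poor endo/exo discrimination, so the C4/C5 relationship is not secured either. A3 must bond its quaternary carbon to the substituted diene terminus next to a quaternary centre. A1 holds the vicinal C8/C9 pair in an open chain, which is harder to make than by cuprate addition to a ring. The aldehyde must still be oxidised and C12–C15 appended from a one-carbon stub.
- Comparison: against the shorter core assembly, the chosen plan sets C8/C9 by a reliable cyclic addition and gives C4 and C5 each its own control element.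

**Alternative 2:** The C9 methyl is cut as part of a cyclopropane (bonds C9–C20 and C10–C20). Forward, a hydroxyl-directed zinc carbenoid (Simmons–Smith type) would add to the tetrasubstituted C9=C10 alkene of the allylic alcohol A5 to give the cyclopropyl carbinol A6. A radical generated at C1 would then open the C10–C20 bond, leaving C20 as the methyl group and the alkene at C1=C10.
- Merits: the directed methylene transfer sets the C9 quaternary centre with high fidelity. The fragmentation places the alkene without acid and without a displacement at a hindered carbinol, which is better than the chosen plan's diazene step.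
- Weak points: A5 must already contain C4, C5, C8, the C1 carbinol, the full side chain and a tetrasubstituted alkene, none of which the key step helps to make. The cyclopropylcarbinyl radical can also cleave C9–C10, giving a tertiary radical and a seven-membered ring B. The route to A5 is long and linear.
- Comparison: the chosen plan answers C9 early and cheaply, and uses its key step to build ring A rather than to correct one substituent.

**Alternative 3:** Ring A is cut at C4–C5 as a 6π-electrocyclisation retron. Forward, semihydrogenation of the dienyne A7 over a Lindlar-type catalyst gives the (1Z)-triene A8, which closes disrotatorily to the cyclohexadiene A9.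
- Merits: the relative configuration of C4 and C5 is written into the C3=C4 geometry and transferred stereospecifically. This is a firmer answer to C4 than the catalyst-controlled methylation of the chosen plan. The side chain can be complete before the ring closure.
- Weak points: the two disrotatory senses are again told apart only by C9, so the correct C4/C5 pair would form beside its mirror-configured pair. The C4 terminus is fully substituted with the ester pointing inward, which raises the barrier and invites hydrogen shifts in the triene. A9 needs a selective reduction of C2=C3 beside C1=C10. The geometrically pure trisubstituted enyne ester A7 is not trivial to make.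
- Comparison: the chosen plan has weaker relative control at C4, but its absolute control at C5 is by reagent and its ring closure carries no stereochemical burden.

Key step: step 7

Assumption: atom labels C1–C20 follow halimane numbering throughout; compounds 1, 4, 7 and 25 are taken as purchasable, and the enantiopurity of 8 is immaterial because its stereocentre is enolised.

## Route

Step 1
Reactants: 1 (R)-4-methylcyclohex-2-en-1-one
Product: 2 trimethyl{[(3S,4R)-3,4-dimethylcyclohex-1-en-1-yl]oxy}silane
Conditions: MeMgBr, CuBr·SMe2 (5 mol %), TMSCl, DMPU, THF, −78 °C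
Reagents that add atoms: methylmagnesium bromide, C[Mg]Br; chlorotrimethylsilane, C[Si](C)(C)Cl
Why: Copper-catalysed conjugate addition of a Grignard reagent with in situ silylation gives the regiodefined silyl enol ether; methyl enters anti to the C8 methyl, but this new centre is erased in step 2.

Step 2
Reactants: 2 trimethyl{[(3S,4R)-3,4-dimethylcyclohex-1-en-1-yl]oxy}silane
Product: 3 (R)-3,4-dimethylcyclohex-2-en-1-one
Conditions: Pd(OAc)2 (10 mol %), O2 (1 atm), DMSO, rt
Reagents that add atoms: none
Why: Saegusa–Ito oxidation; the palladium enolate can lose only the hydrogen on the methyl-bearing carbon, so the enone forms on that side, and C8, which is never enolised, keeps its configuration.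

Step 3
Reactants: 3 (R)-3,4-dimethylcyclohex-2-en-1-one; 4 vinylmagnesium bromide
Product: 6 (3S,4R)-3-ethenyl-3,4-dimethylcyclohex-1-en-1-yl trifluoromethanesulfonate, via bromomagnesium enolate 5 (not isolated)
Conditions: 4, CuBr·SMe2 (20 mol %), THF, −40 °C; then N-(5-chloropyridin-2-yl)bis(trifluoromethanesulfonyl)imide (Comins' reagent), −78 °C → rt
Reagents that add atoms: N-(5-chloropyridin-2-yl)bis(trifluoromethanesulfonyl)imide, O=S(=O)(N(c1ccc(Cl)cn1)S(=O)(=O)C(F)(F)F)C(F)(F)F
Why: Copper-catalysed 1,4-addition to the β,β-disubstituted enone followed by O-triflation of the regiodefined enolate; the C8 methyl sits pseudoaxial to avoid strain with the C9 methyl and the vinyl group adds axially to the opposite face, which sets C9 (vinyl trans to C17, C20 cis to C17).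

Step 4
Reactants: 7 5-tert-butyl 1-methyl L-glutamate hydrochloride
Product: 8 5-tert-butyl 1-methyl (2S)-2-bromopentanedioate
Conditions: NaNO2, 2 M aq. HBr, 0 °C → rt
Reagents that add atoms: hydrogen bromide, Br
Why: Diazotisation of the α-amino ester with bromide capture through the α-lactone (net retention); tert-butyl esters survive cold dilute HBr in this standard preparation of 2-bromoglutarates.

Step 5
Reactants: 6 (3S,4R)-3-ethenyl-3,4-dimethylcyclohex-1-en-1-yl trifluoromethanesulfonate; 8 5-tert-butyl 1-methyl (2S)-2-bromopentanedioate
Product: 10 5-tert-butyl 1-methyl 2-[(3S,4R)-3-ethenyl-3,4-dimethylcyclohex-1-en-1-yl]pentanedioate (both C4 epimers), via bromozinc ester enolate 9 (not isolated)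
Conditions: 8, Zn dust (TMSCl-activated), THF, rt; then 6, Pd(OAc)2 (5 mol %), XPhos (10 mol %), THF, 60 °C
Reagents that add atoms: none
Why: Reformatsky reagent formation followed by Negishi-type α-alkenylation of the zinc ester enolate with the enol triflate on zerovalent palladium formed in situ; the nearly neutral zinc enolate keeps the alkene out of conjugation and leaves both esters intact.

Step 6
Reactants: 10 5-tert-butyl 1-methyl 2-[(3S,4R)-3-ethenyl-3,4-dimethylcyclohex-1-en-1-yl]pentanedioate
Product: 12 4-[(3S,4R)-3-ethenyl-3,4-dimethylcyclohex-1-en-1-yl]-5-methoxy-5-oxopentanoic acid (both C4 epimers), via trimethylsilyl ester 11 (not isolated)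
Conditions: TMSOTf, 2,6-lutidine, CH2Cl2, 0 °C → rt; aq. NH4Cl work-up
Reagents that add atoms: none
Why: Silyl triflate-mediated tert-butyl ester cleavage (O-silylation, loss of isobutene, hydrolysis of the silyl ester on work-up); no free strong acid meets the trisubstituted alkene, and the methyl ester is untouched.

Step 7
Reactants: 12 4-[(3S,4R)-3-ethenyl-3,4-dimethylcyclohex-1-en-1-yl]-5-methoxy-5-oxopentanoic acid
Product: 14 methyl (5S,6R)-5-ethenyl-5,6-dimethyl-4-oxo-1,2,3,4,5,6,7,8-octahydronaphthalene-1-carboxylate (both C4 epimers), via mixed trifluoroacetic anhydride 13 (not isolated)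
Conditions: (CF3CO)2O, CH2Cl2, 0 °C → rt; then Et3N, 0 °C
Reagents that add atoms: none
Why: (CF3CO)2O turns the acid into the mixed anhydride 13, an acylium equivalent whose acyl carbon C1 attacks the hydrogen-bearing alkene carbon C10 while positive charge builds on the tertiary C5. Ring A closes in the 6-endo mode with respect to the alkene (both alkene carbons become ring members); the alternative bond to C5 would give a spiro five-membered ketone and a secondary cation at C10 beside the quaternary C9, so tether length and cation stability agree on C10. Loss of the C10 proton, directly or by elimination of a transient tertiary trifluoroacetate on addition of Et3N, gives the enone with the carbonyl at C1 and the alkene at C5=C10. The closest known reaction type is the anhydride-promoted intramolecular Friedel–Crafts-type acylation of cyclohexenes by a tethered carboxylic acid, as in the closure of 4-(cyclohex-1-enyl)butanoic acids to octalones. No stereocentre is created: C5 and C10 end as sp2 carbons and C4 stays epimeric. Only regiochemistry is required, and any β,γ-unsaturated isomer is equilibrated by the amine and in any case gives the same dienolate in step 8. The monosubstituted C9 vinyl group is out of reach of C1 and too electron-poor to compete, and the methyl ester is inert.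

Step 8
Reactants: 14 methyl (5S,6R)-5-ethenyl-5,6-dimethyl-4-oxo-1,2,3,4,5,6,7,8-octahydronaphthalene-1-carboxylate
Product: 16 methyl (1R,5S,6R)-5-ethenyl-1,5,6-trimethyl-4-oxo-1,2,3,4,5,6,7,8-octahydronaphthalene-1-carboxylate, via caesium dienolate 15 (not isolated)
Conditions: MeI, O-allyl-N-(9-anthracenylmethyl)cinchoninium or -cinchonidinium bromide (10 mol %, the pseudo-enantiomer that delivers 16), CsOH·H2O, toluene/CH2Cl2 (7:3), −40 °C
Reagents that add atoms: iodomethane, CI
Why: Proposed new method: deprotonation at C4, the most acidic site (α to the ester and vinylogously γ to the C1 ketone), gives a planar dienolate into which both C4 epimers of 14 converge; C-methylation should go to C4 because the other carbon terminus, C10, is fully substituted and flanked by the quaternary C9 (in Hagemann-type esters with a free α-carbon the electrophile goes there instead); the substrate's own stereocentres are remote from C4, so the face should be chosen by the chiral ammonium counter-ion in the contact ion pair; the closest known reaction type is the cinchona-ammonium phase-transfer alkylation of cyclic β-keto esters and related 1,3-dicarbonyl enolates to quaternary centres; the sense of induction cannot be predicted for this enolate class, so the salt that favours 16 over the C4 epimer is assigned by a test reaction.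

Step 9
Reactants: 16 methyl (1R,5S,6R)-5-ethenyl-1,5,6-trimethyl-4-oxo-1,2,3,4,5,6,7,8-octahydronaphthalene-1-carboxylate
Product: 17 methyl (1R,4R,5S,6R)-5-ethenyl-4-hydroxy-1,5,6-trimethyl-1,2,3,4,5,6,7,8-octahydronaphthalene-1-carboxylate
Conditions: (S)-Me-CBS oxazaborolidine [(S)-1-methyl-3,3-diphenyltetrahydro-1H,3H-pyrrolo[1,2-c][1,3,2]oxazaborole] (0.3 equiv), catecholborane, toluene, −78 °C
Reagents that add atoms: none
Why: Corey–Bakshi–Shibata reduction; the ketone binds the catalyst boron anti to its bulky alkenyl flank (C10) and hydride goes to the α face, giving the 1β-alcohol (1R in halimane numbering) by the same model that gives (R)-carbinols from aryl methyl ketones; reagent control is used because the C9 methyl and vinyl groups differentiate the faces of C1 poorly, and the s-trans enone, the ester and the vinyl group do not react with catecholborane at −78 °C.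

Step 10
Reactants: 17 methyl (1R,4R,5S,6R)-5-ethenyl-4-hydroxy-1,5,6-trimethyl-1,2,3,4,5,6,7,8-octahydronaphthalene-1-carboxylate
Product: 21 methyl (1R,5S,6R,8aR)-5-ethenyl-1,5,6-trimethyl-1,2,3,5,6,7,8,8a-octahydronaphthalene-1-carboxylate, via N-alkyl sulfonylhydrazone 18 (not isolated), via N-alkyl sulfonylhydrazine 19 (not isolated), via allylic diazene 20 (not isolated)
Conditions: N-isopropylidene-N′-(2-nitrobenzenesulfonyl)hydrazine, PPh3, DEAD, THF, 0 °C → rt; then CF3CH2OH/H2O (1:1), rt
Reagents that add atoms: none
Why: Mitsunobu displacement by the sulfonylhydrazone nitrogen inverts C1; solvolysis then releases acetone and the sulfinate to give the monoalkyl diazene on the α face, whose retro-ene loss of N2 passes hydrogen suprafacially to the α face of C5 while the alkene moves to C1=C10 (reductive 1,3-transposition of an allylic alcohol); H5 is thereby fixed by the C1 carbinol configuration.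

Step 11
Reactants: 21 methyl (1R,5S,6R,8aR)-5-ethenyl-1,5,6-trimethyl-1,2,3,5,6,7,8,8a-octahydronaphthalene-1-carboxylate
Product: 23 methyl (1R,5S,6R,8aR)-5-(2-hydroxyethyl)-1,5,6-trimethyl-1,2,3,5,6,7,8,8a-octahydronaphthalene-1-carboxylate, via B-alkyl-9-BBN borane 22 (not isolated)
Conditions: 9-BBN, THF, 0 °C → rt; then aq. NaOH, H2O2, 0 °C
Reagents that add atoms: hydrogen peroxide, OO
Why: Anti-Markovnikov hydroboration–oxidation; 9-BBN selects the monosubstituted vinyl group over the hindered trisubstituted ring alkene, and the ester on the quaternary C4 resists brief cold alkaline peroxide.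

Step 12
Reactants: 23 methyl (1R,5S,6R,8aR)-5-(2-hydroxyethyl)-1,5,6-trimethyl-1,2,3,5,6,7,8,8a-octahydronaphthalene-1-carboxylate
Product: 24 methyl (1R,5S,6R,8aR)-5-(2-iodoethyl)-1,5,6-trimethyl-1,2,3,5,6,7,8,8a-octahydronaphthalene-1-carboxylate
Conditions: I2, PPh3, imidazole, CH2Cl2, 0 °C → rt
Reagents that add atoms: iodine, II
Why: Appel-type iodination of the primary alcohol through the alkoxyphosphonium ion; the buffered medium leaves the C1=C10 alkene where it is.

Step 13
Reactants: 25 methyl (R)-2,2-dimethyl-1,3-dioxolane-4-carboxylate
Product: 26 S-ethyl (R)-2,2-dimethyl-1,3-dioxolane-4-carbothioate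
Conditions: EtSH, AlMe3, CH2Cl2, 0 °C → rt
Reagents that add atoms: ethanethiol, CCS
Why: Ester-to-thioester exchange with the dimethylaluminium thiolate formed from AlMe3 and EtSH; the reagent is Lewis acidic and not basic, so the α-alkoxy centre (the future C14) is not epimerised.

Step 14
Reactants: 24 methyl (1R,5S,6R,8aR)-5-(2-iodoethyl)-1,5,6-trimethyl-1,2,3,5,6,7,8,8a-octahydronaphthalene-1-carboxylate; 26 S-ethyl (R)-2,2-dimethyl-1,3-dioxolane-4-carbothioate
Product: 28 methyl (1R,5S,6R,8aR)-5-{3-[(4R)-2,2-dimethyl-1,3-dioxolan-4-yl]-3-oxopropyl}-1,5,6-trimethyl-1,2,3,5,6,7,8,8a-octahydronaphthalene-1-carboxylate, via alkylzinc iodide 27 (not isolated)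
Conditions: 24, Zn dust (1,2-dibromoethane/TMSCl-activated), DMA/THF, 40 °C; then 26, PdCl2(PPh3)2 (10 mol %), toluene, rt
Reagents that add atoms: none
Why: Zinc insertion into the primary iodide and Fukuyama coupling (oxidative addition of zerovalent palladium into the C–S bond, transmetalation, reductive elimination) give the ketone; the organozinc ignores the methyl ester and does not enolise the α-alkoxy centre.

Step 15
Reactants: 28 methyl (1R,5S,6R,8aR)-5-{3-[(4R)-2,2-dimethyl-1,3-dioxolan-4-yl]-3-oxopropyl}-1,5,6-trimethyl-1,2,3,5,6,7,8,8a-octahydronaphthalene-1-carboxylate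
Product: 29 methyl (1R,5S,6R,8aR)-5-{(3S)-3-[(4R)-2,2-dimethyl-1,3-dioxolan-4-yl]-3-hydroxybutyl}-1,5,6-trimethyl-1,2,3,5,6,7,8,8a-octahydronaphthalene-1-carboxylate
Conditions: MeMgBr (Et2O solution), CH2Cl2, −78 °C
Reagents that add atoms: methylmagnesium bromide, C[Mg]Br
Why: Chelation-controlled Grignard addition (Cram chelate model); magnesium bridges the C13 carbonyl and the C14 oxygen, and methyl attacks the face of the five-membered chelate that carries H14, which gives the (13S) carbinol; the hindered C4 ester does not react at −78 °C.

Step 16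
Reactants: 29 methyl (1R,5S,6R,8aR)-5-{(3S)-3-[(4R)-2,2-dimethyl-1,3-dioxolan-4-yl]-3-hydroxybutyl}-1,5,6-trimethyl-1,2,3,5,6,7,8,8a-octahydronaphthalene-1-carboxylate
Product: 30 methyl (1R,5S,6R,8aR)-5-[(3S,4R)-3,4,5-trihydroxy-3-methylpentyl]-1,5,6-trimethyl-1,2,3,5,6,7,8,8a-octahydronaphthalene-1-carboxylate
Conditions: AcOH/H2O (4:1), 40 °C
Reagents that add atoms: none
Why: Acid-catalysed acetonide hydrolysis in aqueous acetic acid, mild enough for the tertiary alcohol and the C1=C10 alkene.

Step 17
Reactants: 30 methyl (1R,5S,6R,8aR)-5-[(3S,4R)-3,4,5-trihydroxy-3-methylpentyl]-1,5,6-trimethyl-1,2,3,5,6,7,8,8a-octahydronaphthalene-1-carboxylate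
Product: 31 methyl (1R,5S,6R,8aR)-5-[(3S,4R)-4,5-diacetoxy-3-hydroxy-3-methylpentyl]-1,5,6-trimethyl-1,2,3,5,6,7,8,8a-octahydronaphthalene-1-carboxylate (CNP0238486.1)
Conditions: Ac2O, pyridine, CH2Cl2, 0 °C → rt
Reagents that add atoms: acetic anhydride, CC(=O)OC(C)=O
Why: Acylation with Ac2O/pyridine esterifies the primary C15 and secondary C14 hydroxyls; the tertiary C13 hydroxyl is too hindered to react under these conditions, so the target results without a protecting group.

## Compound list

1 | (R)-4-methylcyclohex-2-en-1-one | C[C@@H]1CCC(=O)C=C1 | starting material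
2 | trimethyl{[(3S,4R)-3,4-dimethylcyclohex-1-en-1-yl]oxy}silane | C[Si](C)(C)OC1=C[C@@H](C)[C@H](C)CC1 | intermediate
3 | (R)-3,4-dimethylcyclohex-2-en-1-one | O=C1C=C(C)[C@H](C)CC1 | intermediate
4 | vinylmagnesium bromide | C=C[Mg]Br | starting material
5 | bromomagnesium (3S,4R)-3-ethenyl-3,4-dimethylcyclohex-1-en-1-olate | Br[Mg]OC1=C[C@@](C)(C=C)[C@H](C)CC1 | intermediate
6 | (3S,4R)-3-ethenyl-3,4-dimethylcyclohex-1-en-1-yl trifluoromethanesulfonate | O=S(=O)(OC1=C[C@@](C)(C=C)[C@H](C)CC1)C(F)(F)F | intermediate
7 | 5-tert-butyl 1-methyl L-glutamate hydrochloride | Cl.COC(=O)[C@@H](N)CCC(=O)OC(C)(C)C | starting material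
8 | 5-tert-butyl 1-methyl (2S)-2-bromopentanedioate | COC(=O)[C@@H](Br)CCC(=O)OC(C)(C)C | intermediate
9 | bromo[5-(tert-butoxy)-1-methoxy-1,5-dioxopentan-2-yl]zinc (Reformatsky reagent of 8) | COC(=O)C([Zn]Br)CCC(=O)OC(C)(C)C | intermediate
10 | 5-tert-butyl 1-methyl 2-[(3S,4R)-3-ethenyl-3,4-dimethylcyclohex-1-en-1-yl]pentanedioate (C4 epimers) | COC(=O)C(CCC(=O)OC(C)(C)C)C1=C[C@@](C)(C=C)[C@H](C)CC1 | intermediate
11 | 1-methyl 5-trimethylsilyl 2-[(3S,4R)-3-ethenyl-3,4-dimethylcyclohex-1-en-1-yl]pentanedioate | COC(=O)C(CCC(=O)O[Si](C)(C)C)C1=C[C@@](C)(C=C)[C@H](C)CC1 | intermediate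
12 | 4-[(3S,4R)-3-ethenyl-3,4-dimethylcyclohex-1-en-1-yl]-5-methoxy-5-oxopentanoic acid (C4 epimers) | COC(=O)C(CCC(=O)O)C1=C[C@@](C)(C=C)[C@H](C)CC1 | intermediate
13 | mixed anhydride of 12 with trifluoroacetic acid | COC(=O)C(CCC(=O)OC(=O)C(F)(F)F)C1=C[C@@](C)(C=C)[C@H](C)CC1 | intermediate
14 | methyl (5S,6R)-5-ethenyl-5,6-dimethyl-4-oxo-1,2,3,4,5,6,7,8-octahydronaphthalene-1-carboxylate (C4 epimers; 5(10)-en-1-one) | COC(=O)C1CCC(=O)C2=C1CC[C@@H](C)[C@]2(C)C=C | intermediate
15 | caesium dienolate of 14 (C1 oxygen through C10 and C5 to C4) | [Cs+].COC(=O)C1=C2CC[C@@H](C)[C@](C)(C=C)C2=C([O-])CC1 | intermediate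
16 | methyl (1R,5S,6R)-5-ethenyl-1,5,6-trimethyl-4-oxo-1,2,3,4,5,6,7,8-octahydronaphthalene-1-carboxylate | COC(=O)[C@]1(C)CCC(=O)C2=C1CC[C@@H](C)[C@]2(C)C=C | intermediate
17 | methyl (1R,4R,5S,6R)-5-ethenyl-4-hydroxy-1,5,6-trimethyl-1,2,3,4,5,6,7,8-octahydronaphthalene-1-carboxylate (1β-alcohol) | COC(=O)[C@]1(C)CC[C@@H](O)C2=C1CC[C@@H](C)[C@]2(C)C=C | intermediate
18 | N-(C1α-alkyl)-N′-isopropylidene-2-nitrobenzenesulfonohydrazide from 17 (C1 inverted) | COC(=O)[C@]1(C)CC[C@H](N(N=C(C)C)S(=O)(=O)c3ccccc3[N+](=O)[O-])C2=C1CC[C@@H](C)[C@]2(C)C=C | intermediate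
19 | N-(C1α-alkyl)-2-nitrobenzenesulfonohydrazide | COC(=O)[C@]1(C)CC[C@H](N(N)S(=O)(=O)c3ccccc3[N+](=O)[O-])C2=C1CC[C@@H](C)[C@]2(C)C=C | intermediate
20 | C1α monoalkyl diazene | COC(=O)[C@]1(C)CC[C@H](N=N)C2=C1CC[C@@H](C)[C@]2(C)C=C | intermediate
21 | methyl (1R,5S,6R,8aR)-5-ethenyl-1,5,6-trimethyl-1,2,3,5,6,7,8,8a-octahydronaphthalene-1-carboxylate | COC(=O)[C@]1(C)CCC=C2[C@H]1CC[C@@H](C)[C@]2(C)C=C | intermediate
22 | B-alkyl-9-borabicyclo[3.3.1]nonane from 21 (boron on C12) | COC(=O)[C@]1(C)CCC=C2[C@H]1CC[C@@H](C)[C@]2(C)CCB3C4CCCC3CCC4 | intermediate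
23 | methyl (1R,5S,6R,8aR)-5-(2-hydroxyethyl)-1,5,6-trimethyl-1,2,3,5,6,7,8,8a-octahydronaphthalene-1-carboxylate | COC(=O)[C@]1(C)CCC=C2[C@H]1CC[C@@H](C)[C@]2(C)CCO | intermediate
24 | methyl (1R,5S,6R,8aR)-5-(2-iodoethyl)-1,5,6-trimethyl-1,2,3,5,6,7,8,8a-octahydronaphthalene-1-carboxylate | COC(=O)[C@]1(C)CCC=C2[C@H]1CC[C@@H](C)[C@]2(C)CCI | intermediate
25 | methyl (R)-2,2-dimethyl-1,3-dioxolane-4-carboxylate | COC(=O)[C@H]1COC(C)(C)O1 | starting material
26 | S-ethyl (R)-2,2-dimethyl-1,3-dioxolane-4-carbothioate | CCSC(=O)[C@H]1COC(C)(C)O1 | intermediate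
27 | alkylzinc iodide from 24 (zinc on C12) | COC(=O)[C@]1(C)CCC=C2[C@H]1CC[C@@H](C)[C@]2(C)CC[Zn]I | intermediate
28 | methyl (1R,5S,6R,8aR)-5-{3-[(4R)-2,2-dimethyl-1,3-dioxolan-4-yl]-3-oxopropyl}-1,5,6-trimethyl-1,2,3,5,6,7,8,8a-octahydronaphthalene-1-carboxylate | COC(=O)[C@]1(C)CCC=C2[C@H]1CC[C@@H](C)[C@]2(C)CCC(=O)[C@H]3COC(C)(C)O3 | intermediate
29 | methyl (1R,5S,6R,8aR)-5-{(3S)-3-[(4R)-2,2-dimethyl-1,3-dioxolan-4-yl]-3-hydroxybutyl}-1,5,6-trimethyl-1,2,3,5,6,7,8,8a-octahydronaphthalene-1-carboxylate | COC(=O)[C@]1(C)CCC=C2[C@H]1CC[C@@H](C)[C@]2(C)CC[C@](C)(O)[C@H]3COC(C)(C)O3 | intermediate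
30 | methyl (1R,5S,6R,8aR)-5-[(3S,4R)-3,4,5-trihydroxy-3-methylpentyl]-1,5,6-trimethyl-1,2,3,5,6,7,8,8a-octahydronaphthalene-1-carboxylate | COC(=O)[C@]1(C)CCC=C2[C@H]1CC[C@@H](C)[C@]2(C)CC[C@](C)(O)[C@@H](CO)O | intermediate
31 | methyl (1R,5S,6R,8aR)-5-[(3S,4R)-4,5-diacetoxy-3-hydroxy-3-methylpentyl]-1,5,6-trimethyl-1,2,3,5,6,7,8,8a-octahydronaphthalene-1-carboxylate (CNP0238486.1) | COC(=O)[C@]1(C)CCC=C2[C@H]1CC[C@@H](C)[C@]2(C)CC[C@](C)(O)[C@@H](COC(C)=O)OC(C)=O | target

## Step count and least certain steps

Total: 17 steps. Longest linear sequence: 15 steps (1 to 31 through steps 1–3, 5–12 and 14–17); steps 4 and 13 prepare the side fragments 8 and 26.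

**Step 8 (C4 methylation).** The chiral ammonium ion may discriminate poorly between the faces of a nearly flat dienolate whose own stereocentres are remote, so that both C4 epimers form. O-methylation or methylation at C2 could also compete, and the hydroxide could saponify the ester before alkylation. The fallback uses known chemistry and sets out from diester 10. Deprotonation with LiN(i-Pr)2 in THF at −78 °C and α-methylation of the ester dienolate with MeI would give 5-tert-butyl 1-methyl 2-[(3S,4R)-3-ethenyl-3,4-dimethylcyclohex-1-en-1-yl]-2-methylpentanedioate F1 as both C4 epimers. TMSOTf/2,6-lutidine as in step 6 would give the acid F2. Closure with (CF3CO)2O as in step 7 would give 16 together with its C4 epimer F3, which are diastereomers and would be separated by chromatography. The fallback rejoins the route at 16. It secures the bond but gives up stereocontrol at C4 and loses the material that ends as F3.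

**Step 7 (key step).** The carboxyl oxygen may capture the C5 cation (δ-lactonisation after protonation of the alkene by liberated CF3CO2H), the alkene may migrate before acylation, and attack at C10 may be slowed by the adjacent quaternary C9. The fallback closes the same C1–C10 bond by a carbonyl-ene reaction, in which no free cation is formed, and sets out from acid 12. Activation with isobutyl chloroformate/N-methylmorpholine and reduction with NaBH4 would give the hydroxy ester F4. Dess–Martin oxidation would give the aldehyde F5. Me2AlCl in CH2Cl2 at −78 °C would induce the ene closure (bond C1–C10, hydrogen taken from C6, tether on the central ene carbon) to the bicyclic homoallylic alcohol F6. Dess–Martin oxidation to the β,γ-unsaturated ketone F7 and conjugation with DBU would give 14, where the fallback rejoins the route.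

**Step 10 (Mitsunobu displacement and diazene rearrangement).** The allylic oxyphosphonium ion next to a tetrasubstituted alkene may ionise, which would erode the inversion at C1 and hence the configuration at C5. Elimination to a diene is also possible, and the displacement may be slow beside the C9 quaternary centre. The fallback sets out from 17. Formylation with acetic formic anhydride/pyridine would give the allylic formate F8. Heating with Pd(OAc)2 and PBu3 (1:1) in THF would ionise the formate anti to the leaving group, and decarboxylation would deliver hydride from the metal on the α face to the more substituted terminus C5 (palladium-catalysed formate hydrogenolysis), giving 21, where it rejoins the route.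

**Step 9 (reagent-controlled reduction).** Hydride delivery to the α face may be slow or mismatched if ring B prefers the conformer with the C9 methyl axial on that face. The fallback leaves out steps 9 and 10 and sets out from 16. Condensation with 4-methylbenzenesulfonohydrazide would give the tosylhydrazone F9. Reduction with catecholborane followed by NaOAc·3H2O and heat would give the same kind of allylic diazene and then 21, where it rejoins the route. Facial selection at C1 is then substrate controlled and less secure.

**Step 5 (zinc enolate coupling).** Transmetalation and reductive elimination may be slow for the α-branched secondary zinc enolate, which would let protodetriflation compete, and the alkene could move into conjugation with the ester. The fallback sets out from triflate 6. Coupling with the unbranched Reformatsky reagent from methyl bromoacetate under the same palladium catalysis would give methyl 2-[(3S,4R)-3-ethenyl-3,4-dimethylcyclohex-1-en-1-yl]acetate F10. Deprotonation with LiN(i-Pr)2 at −78 °C and Michael addition to tert-butyl acrylate would form C3–C4 and give 10, where it rejoins the route.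

**Step 15 (chelation-controlled methyl addition).** Chelation may be incomplete (Felkin–Anh attack or a chelate through the distal dioxolane oxygen), which would give the C13 epimer, and the Grignard reagent may enolise the ketone. The fallback sets C13 and C14 by reagent control and sets out from 21. Hydroboration to 22 and B-alkyl Suzuki–Miyaura coupling with (E)-3-iodobut-2-en-1-ol [PdCl2(dppf), AsPh3, Cs2CO3, DMF/THF/H2O] would give the (E)-allylic alcohol F11. Sharpless epoxidation with Ti(OiPr)4, D-(−)-diethyl tartrate and t-BuOOH would give the (13R,14R)-epoxy alcohol F12. Acid-catalysed hydrolysis (HClO4, THF/H2O) at the tertiary C13 with inversion would give triol 30, where it rejoins the route.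

## Further compounds

F1 | step 8 | 5-tert-butyl 1-methyl 2-[(3S,4R)-3-ethenyl-3,4-dimethylcyclohex-1-en-1-yl]-2-methylpentanedioate (both C4 epimers) | COC(=O)C(C)(CCC(=O)OC(C)(C)C)C1=C[C@@](C)(C=C)[C@H](C)CC1
F2 | step 8 | 4-[(3S,4R)-3-ethenyl-3,4-dimethylcyclohex-1-en-1-yl]-5-methoxy-4-methyl-5-oxopentanoic acid (both C4 epimers) | COC(=O)C(C)(CCC(=O)O)C1=C[C@@](C)(C=C)[C@H](C)CC1
F3 | step 8 | methyl (1S,5S,6R)-5-ethenyl-1,5,6-trimethyl-4-oxo-1,2,3,4,5,6,7,8-octahydronaphthalene-1-carboxylate (C4 epimer of 16) | COC(=O)[C@@]1(C)CCC(=O)C2=C1CC[C@@H](C)[C@]2(C)C=C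
F4 | step 7 | methyl 2-[(3S,4R)-3-ethenyl-3,4-dimethylcyclohex-1-en-1-yl]-5-hydroxypentanoate | COC(=O)C(CCCO)C1=C[C@@](C)(C=C)[C@H](C)CC1
F5 | step 7 | methyl 2-[(3S,4R)-3-ethenyl-3,4-dimethylcyclohex-1-en-1-yl]-5-oxopentanoate | COC(=O)C(CCC=O)C1=C[C@@](C)(C=C)[C@H](C)CC1
F6 | step 7 | methyl (5S,6R)-5-ethenyl-4-hydroxy-5,6-dimethyl-1,2,3,4,4a,5,6,7-octahydronaphthalene-1-carboxylate (mixture at C1, C4 and C10) | COC(=O)C1CCC(O)C2C1=CC[C@@H](C)[C@]2(C)C=C
F7 | step 7 | methyl (5S,6R)-5-ethenyl-5,6-dimethyl-4-oxo-1,2,3,4,4a,5,6,7-octahydronaphthalene-1-carboxylate | COC(=O)C1CCC(=O)C2C1=CC[C@@H](C)[C@]2(C)C=C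
F8 | step 10 | methyl (1R,4R,5S,6R)-5-ethenyl-4-(formyloxy)-1,5,6-trimethyl-1,2,3,4,5,6,7,8-octahydronaphthalene-1-carboxylate | COC(=O)[C@]1(C)CC[C@@H](OC=O)C2=C1CC[C@@H](C)[C@]2(C)C=C
F9 | step 9 | 4-methylbenzenesulfonylhydrazone of 16 (C=N geometry not fixed) | COC(=O)[C@]1(C)CCC(=NNS(=O)(=O)c3ccc(C)cc3)C2=C1CC[C@@H](C)[C@]2(C)C=C
F10 | step 5 | methyl 2-[(3S,4R)-3-ethenyl-3,4-dimethylcyclohex-1-en-1-yl]acetate | COC(=O)CC1=C[C@@](C)(C=C)[C@H](C)CC1
F11 | step 15 | methyl (1R,5S,6R,8aR)-5-[(3E)-5-hydroxy-3-methylpent-3-en-1-yl]-1,5,6-trimethyl-1,2,3,5,6,7,8,8a-octahydronaphthalene-1-carboxylate | COC(=O)[C@]1(C)CCC=C2[C@H]1CC[C@@H](C)[C@]2(C)CC/C(C)=C/CO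
F12 | step 15 | methyl (1R,5S,6R,8aR)-5-{2-[(2R,3R)-3-(hydroxymethyl)-2-methyloxiran-2-yl]ethyl}-1,5,6-trimethyl-1,2,3,5,6,7,8,8a-octahydronaphthalene-1-carboxylate | COC(=O)[C@]1(C)CCC=C2[C@H]1CC[C@@H](C)[C@]2(C)CC[C@@]3(C)O[C@@H]3CO
A1 | alternative 1 | open-chain 1,7-enyne, TBS ether of 2-ethynyl-2,3-dimethylhept-6-en-1-ol with the C8 and C9 configurations of the target | C#C[C@@](C)(CO[Si](C)(C)C(C)(C)C)[C@H](C)CCC=C
A2 | alternative 1 | ring B vinylcyclohexene, TBS ether of (2-ethenyl-1,6-dimethylcyclohex-2-en-1-yl)methanol | C=CC1=CCC[C@@H](C)[C@]1(C)CO[Si](C)(C)C(C)(C)C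
A3 | alternative 1 | methacrolein | CC(=C)C=O
A4 | alternative 1 | bicyclic C19 aldehyde with the C1=C10 alkene and the C11 silyl ether | O=C[C@]1(C)CCC=C2[C@H]1CC[C@@H](C)[C@]2(C)CO[Si](C)(C)C(C)(C)C
A5 | alternative 2 | 9(10)-ene 1α-alcohol with complete side chain (acetonide) | COC(=O)[C@]1(C)CC[C@H](O)C2=C(CC[C@](C)(O)[C@H]3COC(C)(C)O3)[C@H](C)CC[C@@H]12
A6 | alternative 2 | 9,10-methano (cyclopropyl) carbinol | COC(=O)[C@]1(C)CC[C@H](O)[C@]2(C3)[C@H]1CC[C@@H](C)[C@]23CC[C@](C)(O)[C@H]1COC(C)(C)O1
A7 | alternative 3 | dienyne, methyl (2Z)-2-methylpent-2-en-4-ynoate carrying the ring B cyclohexenyl group on C5, side chain as triethylsilyl ether and acetonide | COC(=O)/C(C)=C\C#CC1=CCC[C@@H](C)[C@]1(C)CC[C@](C)(O[Si](CC)(CC)CC)[C@H]2COC(C)(C)O2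
A8 | alternative 3 | (2Z,4Z)-triene from semihydrogenation of A7 | COC(=O)/C(C)=C\C=C/C1=CCC[C@@H](C)[C@]1(C)CC[C@](C)(O[Si](CC)(CC)CC)[C@H]2COC(C)(C)O2
A9 | alternative 3 | bicyclic 1(10),2-diene methyl ester | COC(=O)[C@]1(C)C=CC=C2[C@H]1CC[C@@H](C)[C@]2(C)CC[C@](C)(O[Si](CC)(CC)CC)[C@H]1COC(C)(C)O1
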